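# Proposed total synthesis of CNP0408176.0 (compound 21)

## Structural features

Compound 21 (C26H32O6) is an achiral dihydrochalcone. Two benzene rings are joined by a C(=O)–CH2–CH2 chain, so there are no stereocentres at all, adjacent or otherwise. Every problem is therefore one of regiochemistry or chemoselectivity.

Ring A is a pentasubstituted phloroglucinol nucleus. The oxygen para to the acyl group is O1 of a 2,2-dimethyl-3,4-dihydro-2H-pyran fused at C4a–C8a. The acyl carbon sits on C6 between the carbonyl-chelated hydroxyls at C5 and C7, and only C8 bears hydrogen.

Ring B is 1,3,4,5-tetrasubstituted, with the chain at C1', a free OH at C3', OMe at C4' and prenyl at C5'. This is an isovanilloid oxygen pattern (3-OH, 4-OMe), not a vanilloid one.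

The fragile groups are:
- the trisubstituted prenyl alkene, which is sensitive to catalytic hydrogenation, strong acid and electrophiles;
- the three electron-rich phenols;
- the tertiary O1–C2 ether under forcing acid, because opening and reclosure onto C5–O would formally move the acyl group from C6 to C8.

The real difficulty is threefold. The acyl group must be placed at C6 rather than C8 on a ring whose three oxygens are electronically alike. It must be decided which oxygen becomes O1. The pyran and the linker must be saturated without touching the prenyl group.

The key step exploits the ortho relationship of O1–C8a and C4–C4a. The four atoms O1–C8a–C4a–C4 form the 1-oxadiene of an ortho-quinone methide, and C3–C2 with its gem-dimethyl group is 2-methylpropene.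

## Logic of the disconnections

**21 ⇒ 20.** The phenolic O–H bonds at C5, C7 and C3' are traced back to O–CH2OCH3 acetal bonds. One protecting group at all three sites means a single final operation, and on ring A the same acetals act as directing groups for the fragment union. The skeleton is not simplified, but every acidic proton disappears, as organolithium chemistry requires. The forward step must cleave three aryl acetals with acid mild enough to spare the prenyl alkene and the O1–C2 ether. This is helped because the ortho neighbour of the prenyl group is OMe rather than OH, so no second pyran can form.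

**20 ⇒ 7 + 17 (through 18 and 19).** The C6–C(=O) bond is cut. This is the most convergent cut, giving two fragments of similar size with no functional group shared between them. C6 is the only ring position flanked by two acetal oxygens, so it can become a carbanion by directed metalation. The forward step needs lithiation at C6 and not at C8. It also needs an acyl donor that stops at the ketone stage, which the N-methoxy-N-methylamide function of 17 provides through 19.

**7 ⇒ 4 + 5 (through 6).** C4–C3 and O1–C2 are cut together, which removes the whole pyran ring in one operation. What remains is a trisubstituted arene and a C4 feedstock gas. The cut fits because O1 and C4 stand on neighbouring arene carbons. The forward step requires that water leaves 4 under neutral conditions and that exactly one phenol is free, so that O1 is unambiguous. The weakly reactive 5 must also outrun self-condensation of 4 with 6. The acetal groups of 4 are kept on purpose: they leave one phenol free, tolerate acid-free thermolysis and later direct the lithiation. Compound 4 is made fresh and handled without acid.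

**4 ⇒ 3 ⇒ 1 + 2.** The benzylic C–H bond (reduction) and two O–CH2 bonds (protection) are removed. This leads to a commercial aldehyde that already carries C4 of the chroman at the correct oxidation state for a hydride step. The forward protection relies on the hydrogen bond between one ortho hydroxyl and the formyl oxygen to leave that hydroxyl unalkylated. The reduction must be stopped at the alcohol stage.

**17 ⇒ 15 + 16.** The C5'–CH2 bond to the prenyl group is cut. Introducing the alkene last on ring B means that the only hydrogenation of the route (step 8) takes place before any prenyl group exists. The forward coupling must deliver the linear rather than the 1,1-dimethylallyl isomer, and it must tolerate the amide.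

**15 ⇒ 14 ⇒ 12 + 13.** The Cα–Cβ bond of the linker is cut at the alkene level. Compound 13 brings in both linker carbons and the finished acyl-transfer function in one olefination. The forward reduction must saturate a conjugated C=C bond without hydrogenolysis of C–Br or of the N–O bond.

**12 ⇒ 11 ⇒ 9 ⇒ 8 (with 2 and 10).** Only O–C bonds are changed here. Compound 8 is cheap and has bromine at the future prenyl site, but it carries OMe at C3 and OH at C4, the reverse of ring B of 21. Simply protecting its phenol would lead to the wrong regioisomer. The pattern is therefore inverted by cleaving the C3–OCH3 bond and then methylating the more acidic C4–OH. The remaining C5–OH (C3'–OH of 21) is masked afterwards. The forward methylation must distinguish the two catechol hydroxyls.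

## Other disconnections considered

**Alternative 1:**

*Cut and forward step.* C7–O and C6–C(=O) are cut together. The bis-MOM ether A1, one deprotection short of 21, then comes from the ortho-silylaryl triflate A2 and the ring B acid A4. In the forward direction CsF would remove silicon from A2, triflate would leave, and the C6–C7 aryne A3 would form. The carboxylate of A4 should add through oxygen at C7, the terminus remote from the C5 acetal oxygen. The developing carbanion is best accommodated at C6, next to that inductively withdrawing oxygen. The C6 anion then attacks the newly formed ester carbonyl, and the strained adduct opens to the ortho-hydroxyaryl ketone.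

*In its favour.* One C–O and one C–C bond form in a single, nearly neutral operation. No organolithium meets ring B, the acid needs no activation, and only two acetals remain.

*Where it is better or equal.* It is the better plan on positional certainty of the acyl group. The site is defined by where silicon and triflate sit, not by a competition between C6–H and C8–H. It is equal in convergence and in the end game.

*Against it.*
- A2 still requires the chroman, so no pyran construction is saved.
- A2 then needs C5–O/C7–O differentiation, C6 silylation (which itself depends on a C6-selective metalation) and triflation, roughly four extra operations.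
- Proton transfer from a second molecule of A4 to the aryl anion can end at the simple aryl ester.
- The prenyl group of A4, with its allylic hydrogens, is an ene partner for A3.

Overall it is longer, and its key step has more escape channels.

**Alternative 2:**

*Cut and forward step.* C4a–C4 is cut at the chromene oxidation level, so the chromene A5 arises from the para-O-(1,1-dimethylpropargyl) ether A6. Heating A6 should trigger an aromatic [3,3] shift to either ortho carbon. Rearomatisation, a 1,5-hydrogen shift and an oxa-6π electrocyclisation then follow.

*In its favour.* Ring A of A6 has a local mirror plane, so both ortho carbons are identical and no regioisomer can arise. O1 is defined by alkylating the only non-chelated ring A hydroxyl. The cascade is unimolecular and needs no gas or pressure vessel.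

*Where it is better.* On regiochemical certainty and on the kinetic reliability of the ring closure, this alternative is better than the chosen plan.

*Against it.*
- A5 has the wrong oxidation level, so C3=C4 must be saturated in the presence of the prenyl alkene. Differentiating a cis-disubstituted styrene-type alkene from a trisubstituted one with diimide or RhCl(PPh3)3/H2 is plausible but not secure. The chosen plan never faces this question.
- The tertiary propargyl ether must be placed on one of four phenols, so ring B needs masking.
- The acylphloroglucinol core of A6 has to come either from a Lewis-acid acylation that the prenyl group tolerates poorly, or from a chalcone whose reduction again meets the prenyl group.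

The step count is about equal.

**Alternative 3:**

*Cut and forward step.* Ring A itself is dismantled (C6–C7, C4a–C5 and C7–C8). The racemic phenol A7 is then traced to the pyran-fused cyclobutenone A8 and the ring B siloxyalkyne A9. On heating, A8 should open to the vinylketene A10. The nucleophilic alkyne carbon of A9 adds to the ketene carbonyl in a [2+2] sense. The new cyclobutenone opens (4π) and the dienylketene closes (6π), then tautomerises to the phenol.

*In its favour.* The mechanism places all five substituents without ambiguity: C7–OH comes from the ketene, the chain sits at C6, and the siloxy group sits at C5. The conditions are neutral.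

*Where it is better or equal.* On regiochemical certainty at ring A it is better than the chosen plan. In convergence it is equal.

*Against it.*
- It constructs a phloroglucinol ring that can be bought.
- Both A8 and A9 are multi-step speciality compounds, and A9 is a sensitive ynol ether with a propargylic silyl ether.
- A7 carries a carbinol stereocentre that is created only to be destroyed.
- The end game needs two desilylations, an oxidation and an acetal cleavage. The benzylic carbinol next to the free C7–OH is itself prone to ionise during these steps.

In step economy it is clearly inferior.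

Key step: step 3

Assumption: chroman numbering (O1, C2–C4, C4a, C5–C8, C8a) is used for ring A and primed locants for ring B (C1' bears the chain). Compound 21 has no stereocentre and its only alkene ends in two identical methyl groups, so it needs no stereodescriptor.

## Route

Step 1
Reactants: 1 2,4,6-trihydroxybenzaldehyde; 2 chloromethyl methyl ether
Product: 3 2-hydroxy-4,6-bis(methoxymethoxy)benzaldehyde
Conditions: MOMCl (2.2 equiv), i-Pr2NEt (2.5 equiv), CH2Cl2, 0 °C to rt
Reagents that add atoms: chloromethyl methyl ether (2), COCCl
Why: Williamson-type O-alkylation (MOM protection); the para hydroxyl and one ortho hydroxyl react, whereas the last ortho hydroxyl is held in a hydrogen bond to the formyl oxygen and is a poor nucleophile under amine-base conditions, so it stays free when the reagent is limited to about two equivalents.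

Step 2
Reactants: 3 2-hydroxy-4,6-bis(methoxymethoxy)benzaldehyde
Product: 4 2-(hydroxymethyl)-3,5-bis(methoxymethoxy)phenol
Conditions: NaBH4 (1.0 equiv), THF/MeOH 4:1, −10 to 0 °C, 20 min; pH 7 phosphate buffer; concentrated below 25 °C, used crude the same day
Reagents that add atoms: none
Why: Borohydride 1,2-reduction of an aryl aldehyde, to which MOM acetals are inert. Low temperature, short contact time and a neutral quench are chosen because the product ionises easily at its benzylic carbon, and for the same reason it is not chromatographed.

Step 3
Reactants: 4 2-(hydroxymethyl)-3,5-bis(methoxymethoxy)phenol; 5 2-methylpropene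
Product: 7 5,7-bis(methoxymethoxy)-2,2-dimethylchroman, via ortho-quinone methide 6 (not isolated)
Conditions: 5 (ca. 100 equiv, condensed in at −78 °C), toluene (0.02 M in 4), 2,6-di-tert-butyl-4-methylpyridine (10 mol %), steel autoclave, 115–120 °C
Reagents that add atoms: 2-methylpropene (5), CC(C)=C
Why: Thermal 1,4-elimination of water from 4, assisted by the phenol-to-carbinol hydrogen bond and by the two acetal-oxygen donors ortho and para to the benzylic carbon, should give the 1-oxadiene 6 reversibly and in low stationary concentration. Compound 6 is then captured by 5 in an inverse-electron-demand hetero-Diels–Alder reaction, the known route from salicyl alcohols and alkenes to chromans. The six-membered dihydropyran ring closes in an intermolecular [4+2] mode (O1–C8a–C4a–C4 from 6, C3–C2 from 5) that is concerted but asynchronous: C4–C3 bonding runs ahead, partial positive charge gathers on the tertiary carbon, and the carbonyl oxygen closes O1–C2 as ring A regains aromaticity, which makes the capture irreversible. No stereocentre is formed, because C2 carries two methyl groups and C3 and C4 are methylene carbons. The 2,2-dimethyl rather than 3,3-dimethyl orientation follows from pairing the electrophilic methylene terminus of 6 with the nucleophilic CH2 terminus of 5, and the identity of O1 is fixed because 4 has only one free phenol. Selectivity against self-condensation (attack of the electron-rich ring of a second molecule of 4 on 6) is secured by concentration, about 2 M alkene against 0.02 M substrate, while rehydration and O-adducts are reversible and return to 6. The hindered pyridine keeps the medium free of stray acid, which protects the MOM acetals, suppresses acetal exchange with the benzylic hydroxyl and prevents cationic oligomerisation of 5.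

Step 4
Reactants: 8 5-bromovanillin (3-bromo-4-hydroxy-5-methoxybenzaldehyde)
Product: 9 3-bromo-4,5-dihydroxybenzaldehyde
Conditions: AlCl3 (1.2 equiv), pyridine (4.5 equiv), CH2Cl2, reflux; then 2 M HCl
Reagents that add atoms: none
Why: Chelation-assisted cleavage of an ortho-hydroxyaryl methyl ether; aluminium binds the phenoxide and the neighbouring methoxy oxygen, pyridine removes the activated methyl group by SN2, and the aldehyde and aryl bromide are untouched. The step opens the inversion of the oxygen pattern, because 8 has OMe and OH the wrong way round for ring B of 21 (9 is also sold, which would save this step).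

Step 5
Reactants: 9 3-bromo-4,5-dihydroxybenzaldehyde; 10 iodomethane
Product: 11 3-bromo-5-hydroxy-4-methoxybenzaldehyde
Conditions: MeI (1.05 equiv), Li2CO3 (1.1 equiv), DMF, 45 °C
Reagents that add atoms: iodomethane (10), CI
Why: Regioselective Williamson methylation; the C4 hydroxyl, para to the formyl group and ortho to bromine, is distinctly the more acidic, so with a weak base only its phenoxide is present in useful amount and one equivalent of MeI should alkylate there. The same acidity-controlled selectivity is established for protocatechualdehyde derivatives.

Step 6
Reactants: 11 3-bromo-5-hydroxy-4-methoxybenzaldehyde; 2 chloromethyl methyl ether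
Product: 12 3-bromo-4-methoxy-5-(methoxymethoxy)benzaldehyde
Conditions: MOMCl (1.3 equiv), i-Pr2NEt (1.6 equiv), CH2Cl2, 0 °C to rt
Reagents that add atoms: chloromethyl methyl ether (2), COCCl
Why: Standard MOM protection of the single remaining phenol; the group survives base, hydrogenation, cross-coupling and organolithium addition, and it leaves in the same final step as the ring A acetals.

Step 7
Reactants: 12 3-bromo-4-methoxy-5-(methoxymethoxy)benzaldehyde; 13 diethyl [2-(methoxy(methyl)amino)-2-oxoethyl]phosphonate
Product: 14 (E)-3-[3-bromo-4-methoxy-5-(methoxymethoxy)phenyl]-N-methoxy-N-methylprop-2-enamide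
Conditions: 13 (1.2 equiv), NaH (1.2 equiv), THF, 0 °C to rt
Reagents that add atoms: diethyl [2-(methoxy(methyl)amino)-2-oxoethyl]phosphonate (13), CCOP(=O)(CC(=O)N(C)OC)OCC
Why: Horner–Wadsworth–Emmons olefination of a non-enolisable aryl aldehyde with a stabilised phosphonate, expected to be E-selective. It installs both linker carbons and the Weinreb amide at once, and the alkene geometry is erased in step 8.

Step 8
Reactants: 14 (E)-3-[3-bromo-4-methoxy-5-(methoxymethoxy)phenyl]-N-methoxy-N-methylprop-2-enamide
Product: 15 3-[3-bromo-4-methoxy-5-(methoxymethoxy)phenyl]-N-methoxy-N-methylpropanamide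
Conditions: H2 (4 bar), RhCl(PPh3)3 (5 mol %), THF/t-BuOH 1:1, 45 °C
Reagents that add atoms: none
Why: Homogeneous hydrogenation with the Wilkinson catalyst, which saturates disubstituted alkenes but does not hydrogenolyse aryl bromides or N–O bonds as heterogeneous palladium would. It is the only hydrogenation of the route and comes before any prenyl group is present.

Step 9
Reactants: 15 3-[3-bromo-4-methoxy-5-(methoxymethoxy)phenyl]-N-methoxy-N-methylpropanamide; 16 4,4,5,5-tetramethyl-2-(3-methylbut-2-enyl)-1,3,2-dioxaborolane
Product: 17 N-methoxy-3-[4-methoxy-3-(methoxymethoxy)-5-(3-methylbut-2-enyl)phenyl]-N-methylpropanamide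
Conditions: 16 (1.5 equiv), PdCl2(dppf) (5 mol %), K3PO4 (3 equiv), THF/H2O 10:1, 65 °C
Reagents that add atoms: 4,4,5,5-tetramethyl-2-(3-methylbut-2-enyl)-1,3,2-dioxaborolane (16), CC(C)=CCB1OC(C)(C)C(C)(C)O1
Why: Suzuki–Miyaura coupling of an aryl bromide with a prenylboronate; zerovalent palladium inserts into C–Br, and after transmetalation the aryl(π-prenyl)palladium species should eliminate reductively at the unsubstituted CH2 terminus, a preference reinforced by the wide-bite-angle diphosphine. The amide and the acetal are inert to aqueous phosphate.

Step 10
Reactants: 7 5,7-bis(methoxymethoxy)-2,2-dimethylchroman; 17 N-methoxy-3-[4-methoxy-3-(methoxymethoxy)-5-(3-methylbut-2-enyl)phenyl]-N-methylpropanamide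
Product: 20 1-[5,7-bis(methoxymethoxy)-2,2-dimethylchroman-6-yl]-3-[4-methoxy-3-(methoxymethoxy)-5-(3-methylbut-2-enyl)phenyl]propan-1-one, via C6-aryllithium 18 (not isolated), via lithium hemiaminal chelate 19 (not isolated)
Conditions: 7 (1.15 equiv), n-BuLi (1.1 equiv), THF, 0 °C, 1 h; 17 (1.0 equiv), −78 to 0 °C; sat. aq NH4Cl
Reagents that add atoms: none
Why: Directed ortho-metalation followed by Weinreb ketone synthesis; C6–H lies between two chelating MOM groups, the C5 one being pushed toward C6 by the C4 methylene, whereas C8–H has only one MOM group and a poorly coordinating tertiary alkyl ether beside it. The chelate 19 does not collapse until the quench, so no second addition can occur. A D2O quench of an aliquot should confirm the lithiation site before 17 is committed.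

Step 11
Reactants: 20 1-[5,7-bis(methoxymethoxy)-2,2-dimethylchroman-6-yl]-3-[4-methoxy-3-(methoxymethoxy)-5-(3-methylbut-2-enyl)phenyl]propan-1-one
Product: 21 1-(5,7-dihydroxy-2,2-dimethylchroman-6-yl)-3-[3-hydroxy-4-methoxy-5-(3-methylbut-2-enyl)phenyl]propan-1-one (target)
Conditions: HCl (0.5 M in MeOH), MeOH/THF, 40 °C
Reagents that add atoms: none
Why: Acid-catalysed transacetalisation of aryl MOM ethers to methanol; the two acetals ortho to the ketone are especially labile. The prenyl group has no ortho hydroxyl to cyclise onto, and the chroman ether needs far stronger acid to open, so dilute acid at mild temperature should be selective.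

## Compound list

1 | 2,4,6-trihydroxybenzaldehyde | O=Cc1c(O)cc(O)cc1O | starting material
2 | chloromethyl methyl ether | COCCl | starting material
3 | 2-hydroxy-4,6-bis(methoxymethoxy)benzaldehyde | O=Cc1c(O)cc(OCOC)cc1OCOC | intermediate
4 | 2-(hydroxymethyl)-3,5-bis(methoxymethoxy)phenol | OCc1c(O)cc(OCOC)cc1OCOC | intermediate
5 | 2-methylpropene | CC(C)=C | starting material
6 | 3,5-bis(methoxymethoxy)-6-methylidenecyclohexa-2,4-dien-1-one (ortho-quinone methide, not isolated) | C=C1C(=O)C=C(OCOC)C=C1OCOC | intermediate
7 | 5,7-bis(methoxymethoxy)-2,2-dimethylchroman | COCOc1cc(OCOC)c2c(c1)OC(C)(C)CC2 | intermediate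
8 | 5-bromovanillin | COc1cc(C=O)cc(Br)c1O | starting material
9 | 3-bromo-4,5-dihydroxybenzaldehyde | O=Cc1cc(O)c(O)c(Br)c1 | intermediate
10 | iodomethane | CI | starting material
11 | 3-bromo-5-hydroxy-4-methoxybenzaldehyde | COc1c(O)cc(C=O)cc1Br | intermediate
12 | 3-bromo-4-methoxy-5-(methoxymethoxy)benzaldehyde | COCOc1cc(C=O)cc(Br)c1OC | intermediate
13 | diethyl [2-(methoxy(methyl)amino)-2-oxoethyl]phosphonate | CCOP(=O)(CC(=O)N(C)OC)OCC | starting material
14 | (E)-3-[3-bromo-4-methoxy-5-(methoxymethoxy)phenyl]-N-methoxy-N-methylprop-2-enamide | CON(C)C(=O)/C=C/c1cc(Br)c(OC)c(OCOC)c1 | intermediate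
15 | 3-[3-bromo-4-methoxy-5-(methoxymethoxy)phenyl]-N-methoxy-N-methylpropanamide | CON(C)C(=O)CCc1cc(Br)c(OC)c(OCOC)c1 | intermediate
16 | 4,4,5,5-tetramethyl-2-(3-methylbut-2-enyl)-1,3,2-dioxaborolane | CC(C)=CCB1OC(C)(C)C(C)(C)O1 | starting material
17 | N-methoxy-3-[4-methoxy-3-(methoxymethoxy)-5-(3-methylbut-2-enyl)phenyl]-N-methylpropanamide | CON(C)C(=O)CCc1cc(OCOC)c(OC)c(CC=C(C)C)c1 | intermediate
18 | [5,7-bis(methoxymethoxy)-2,2-dimethylchroman-6-yl]lithium (not isolated) | [Li]c1c(OCOC)cc2c(c1OCOC)CCC(C)(C)O2 | intermediate
19 | lithium 1-[5,7-bis(methoxymethoxy)-2,2-dimethylchroman-6-yl]-1-[methoxy(methyl)amino]-3-[4-methoxy-3-(methoxymethoxy)-5-(3-methylbut-2-enyl)phenyl]propan-1-olate (racemic, not isolated) | [Li]OC(CCc1cc(OCOC)c(OC)c(CC=C(C)C)c1)(N(C)OC)c1c(OCOC)cc2c(c1OCOC)CCC(C)(C)O2 | intermediate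
20 | 1-[5,7-bis(methoxymethoxy)-2,2-dimethylchroman-6-yl]-3-[4-methoxy-3-(methoxymethoxy)-5-(3-methylbut-2-enyl)phenyl]propan-1-one | O=C(CCc1cc(OCOC)c(OC)c(CC=C(C)C)c1)c1c(OCOC)cc2c(c1OCOC)CCC(C)(C)O2 | intermediate
21 | 1-(5,7-dihydroxy-2,2-dimethylchroman-6-yl)-3-[3-hydroxy-4-methoxy-5-(3-methylbut-2-enyl)phenyl]propan-1-one | COc1c(O)cc(CCC(=O)c2c(O)cc3c(c2O)CCC(C)(C)O3)cc1CC=C(C)C | target

## Step count and least certain steps

Total step count: 11. The longest linear sequence is 8 steps (steps 4–9, then 10 and 11). The ring A branch contributes 3 steps before the union.

**Step 3 (key step).**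
- *Risk.* Bimolecular capture may be too slow. Compound 6 is a donor-stabilised and therefore weakly electrophilic oxadiene, and 5 is an unactivated alkene. Friedel–Crafts-type self-condensation onto the electron-rich ring may then take over. So may acetal exchange between the benzylic hydroxyl and the neighbouring MOM group, or gradual loss of MOM groups during long heating.
- *Fallback.* The ring closure is made unimolecular, setting out from 3. Addition of 2-methylprop-1-enylmagnesium bromide (2.2 equiv, THF, 0 °C) should give racemic 2-(1-hydroxy-3-methylbut-2-enyl)-3,5-bis(methoxymethoxy)phenol F1. Warming F1 in toluene (80–100 °C) expels water to give the vinylogous quinone methide (Z)-3,5-bis(methoxymethoxy)-6-(3-methylbut-2-enylidene)cyclohexa-2,4-dien-1-one F2. This closes by oxa-6π electrocyclisation to 5,7-bis(methoxymethoxy)-2,2-dimethyl-2H-chromene F3. Hydrogenation (H2, Pd/C, EtOAc) at this prenyl-free stage returns to the route at 7.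

**Step 2.**
- *Risk.* Premature ionisation of the benzylic C–O bond may occur. In the reaction flask this allows a second hydride transfer (over-reduction to the methyl level). During work-up and concentration it leads to self-condensation.
- *Fallback.* The route sets out from 3 and changes the leaving group. Reductive amination (Me2NH, NaBH(OAc)3, 1,2-dichloroethane) should give the storable Mannich base 2-[(dimethylamino)methyl]-3,5-bis(methoxymethoxy)phenol F4. Heated with excess 5 as in step 3, F4 releases dimethylamine, passes through 6 and rejoins the route at 7. The liberated amine also keeps the medium basic.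

**Step 8.**
- *Risk.* Hydrogen uptake by the conjugated, electron-poor amide alkene may be sluggish. Forcing the reaction would bring on hydrodebromination.
- *Fallback.* The route avoids metal-catalysed hydrogenation and sets out from 12. Meldrum's acid, Hantzsch ester and catalytic L-proline in EtOH give the Knoevenagel adduct 5-[3-bromo-4-methoxy-5-(methoxymethoxy)benzylidene]-2,2-dimethyl-1,3-dioxane-4,6-dione F5. Hydride transfer in the same flask reduces it to 5-[3-bromo-4-methoxy-5-(methoxymethoxy)benzyl]-2,2-dimethyl-1,3-dioxane-4,6-dione F6. Refluxing aqueous pyridine hydrolyses and decarboxylates F6 to 3-[3-bromo-4-methoxy-5-(methoxymethoxy)phenyl]propanoic acid F7. Coupling with MeNHOMe·HCl (EDC·HCl, Et3N, CH2Cl2) returns to the route at 15.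

**Step 9.**
- *Risk.* Regiocontrol may be lost in the reductive elimination, with bond formation at the tertiary allyl terminus. Protodeboronation of 16 or migration of the alkene into conjugation may also occur.
- *Fallback.* The route removes the regiochemical question and sets out from 15. Suzuki–Miyaura coupling with allylboronic acid pinacol ester (PdCl2(dppf), K3PO4, THF/H2O) gives N-methoxy-3-[4-methoxy-3-(methoxymethoxy)-5-(prop-2-enyl)phenyl]-N-methylpropanamide F8, whose allyl termini are equivalent. Cross-metathesis with excess 2-methylbut-2-ene then returns to the route at 17. The catalyst is the second-generation Grubbs catalyst, RuCl2(H2IMes)(PCy3)(=CHPh), in CH2Cl2 at 40 °C.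

**Step 10.**
- *Risk.* Metalation at C8 may compete with C6. Proton transfer from the α-methylene of 17 to the hindered 18 may also occur in place of addition, which stalls the union.
- *Fallback.* A more electrophilic partner is used, setting out from 17. DIBAL-H (CH2Cl2, −78 °C) gives 3-[4-methoxy-3-(methoxymethoxy)-5-(3-methylbut-2-enyl)phenyl]propanal F9. Addition of 18 (from 7 as in step 10) at −78 °C gives racemic 1-[5,7-bis(methoxymethoxy)-2,2-dimethylchroman-6-yl]-3-[4-methoxy-3-(methoxymethoxy)-5-(3-methylbut-2-enyl)phenyl]propan-1-ol F10. Positional isomers can be separated at this stage. Dess–Martin periodinane (NaHCO3, CH2Cl2) returns to the route at 20.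

## Further compounds

F1 | step 3 | 2-(1-hydroxy-3-methylbut-2-enyl)-3,5-bis(methoxymethoxy)phenol (racemic) | CC(C)=CC(O)c1c(O)cc(OCOC)cc1OCOC
F2 | step 3 | (Z)-3,5-bis(methoxymethoxy)-6-(3-methylbut-2-enylidene)cyclohexa-2,4-dien-1-one (transient) | CC(C)=C/C=C1\C(=O)C=C(OCOC)C=C1OCOC
F3 | step 3 | 5,7-bis(methoxymethoxy)-2,2-dimethyl-2H-chromene | COCOc1cc(OCOC)c2c(c1)OC(C)(C)C=C2
F4 | step 2 | 2-[(dimethylamino)methyl]-3,5-bis(methoxymethoxy)phenol | CN(C)Cc1c(O)cc(OCOC)cc1OCOC
F5 | step 8 | 5-[3-bromo-4-methoxy-5-(methoxymethoxy)benzylidene]-2,2-dimethyl-1,3-dioxane-4,6-dione (transient) | COCOc1cc(C=C2C(=O)OC(C)(C)OC2=O)cc(Br)c1OC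
F6 | step 8 | 5-[3-bromo-4-methoxy-5-(methoxymethoxy)benzyl]-2,2-dimethyl-1,3-dioxane-4,6-dione | COCOc1cc(CC2C(=O)OC(C)(C)OC2=O)cc(Br)c1OC
F7 | step 8 | 3-[3-bromo-4-methoxy-5-(methoxymethoxy)phenyl]propanoic acid | COCOc1cc(CCC(=O)O)cc(Br)c1OC
F8 | step 9 | N-methoxy-3-[4-methoxy-3-(methoxymethoxy)-5-(prop-2-enyl)phenyl]-N-methylpropanamide | CON(C)C(=O)CCc1cc(CC=C)c(OC)c(OCOC)c1
F9 | step 10 | 3-[4-methoxy-3-(methoxymethoxy)-5-(3-methylbut-2-enyl)phenyl]propanal | O=CCCc1cc(OCOC)c(OC)c(CC=C(C)C)c1
F10 | step 10 | 1-[5,7-bis(methoxymethoxy)-2,2-dimethylchroman-6-yl]-3-[4-methoxy-3-(methoxymethoxy)-5-(3-methylbut-2-enyl)phenyl]propan-1-ol (racemic) | OC(CCc1cc(OCOC)c(OC)c(CC=C(C)C)c1)c1c(OCOC)cc2c(c1OCOC)CCC(C)(C)O2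
A1 | alternative 1 | 1-[7-hydroxy-5-(methoxymethoxy)-2,2-dimethylchroman-6-yl]-3-[4-methoxy-3-(methoxymethoxy)-5-(3-methylbut-2-enyl)phenyl]propan-1-one | COCOc1c(C(=O)CCc3cc(OCOC)c(OC)c(CC=C(C)C)c3)c(O)cc2c1CCC(C)(C)O2
A2 | alternative 1 | 5-(methoxymethoxy)-2,2-dimethyl-6-(trimethylsilyl)chroman-7-yl trifluoromethanesulfonate | COCOc1c([Si](C)(C)C)c(OS(=O)(=O)C(F)(F)F)cc2c1CCC(C)(C)O2
A3 | alternative 1 | 6,7-didehydro-5-(methoxymethoxy)-2,2-dimethylchroman (aryne) | COCOC1=C2CCC(C)(C)OC2=CC#C1
A4 | alternative 1 | 3-[4-methoxy-3-(methoxymethoxy)-5-(3-methylbut-2-enyl)phenyl]propanoic acid | OC(=O)CCc1cc(OCOC)c(OC)c(CC=C(C)C)c1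
A5 | alternative 2 | 1-(5,7-dihydroxy-2,2-dimethyl-2H-chromen-6-yl)-3-[3-hydroxy-4-methoxy-5-(3-methylbut-2-enyl)phenyl]propan-1-one | COc1c(O)cc(CCC(=O)c2c(O)cc3c(c2O)C=CC(C)(C)O3)cc1CC=C(C)C
A6 | alternative 2 | 1-[2,6-dihydroxy-4-(2-methylbut-3-yn-2-yloxy)phenyl]-3-[3-hydroxy-4-methoxy-5-(3-methylbut-2-enyl)phenyl]propan-1-one | COc1c(O)cc(CCC(=O)c2c(O)cc(OC(C)(C)C#C)cc2O)cc1CC=C(C)C
A7 | alternative 3 | 6-{1-(tert-butyldimethylsilyloxy)-3-[4-methoxy-3-(methoxymethoxy)-5-(3-methylbut-2-enyl)phenyl]propyl}-2,2-dimethyl-5-(triisopropylsilyloxy)chroman-7-ol (racemic) | COc1c(OCOC)cc(CCC(O[Si](C)(C)C(C)(C)C)c2c(O)cc3c(c2O[Si](C(C)C)(C(C)C)C(C)C)CCC(C)(C)O3)cc1CC=C(C)C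
A8 | alternative 3 | 3,3-dimethyl-2-oxabicyclo[4.2.0]oct-1(6)-en-7-one | CC1(C)CCC2=C(CC2=O)O1
A9 | alternative 3 | tert-butyl-{[5-[4-methoxy-3-(methoxymethoxy)-5-(3-methylbut-2-enyl)phenyl]-1-(triisopropylsilyloxy)pent-1-yn-3-yl]oxy}dimethylsilane (racemic) | COc1c(OCOC)cc(CCC(O[Si](C)(C)C(C)(C)C)C#CO[Si](C(C)C)(C(C)C)C(C)C)cc1CC=C(C)C
A10 | alternative 3 | (6,6-dimethyl-2-methylideneoxan-3-ylidene)methanone (vinylketene) | O=C=C1CCC(C)(C)OC1=C
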